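**Retrosynthetic overview**
1. The three phenols are freed last from benzyl ethers. The aryl ketone beside the labile side-chain CH(CH2OH) centre comes from a benzylic carbinol by late MnO2 oxidation, and that 1,3-diol side chain is built by an Evans syn aldol.
2. The bond between the C3 methylene of the lactone and ring B is cut (Negishi coupling), giving a lactone CH2ZnI fragment and a ring B aryl bromide.
3. The strategy rests on lactone C3. It carries two CH2 groups, the ring C4H2–O and the CH2 bonded to ring B, so with both as CH2OH it is prochiral. The C2 stereocentre (Evans alkylation) alone then decides which CH2OH closes the lactone under equilibrating acid.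
4. Only one ring is formed, the γ-lactone (C4–O bond), in the key step; the three arenes are bought as vanillin-type building blocks.

Key step: step 7

Remark: benzyl diethylphosphonoacetate, 4-(benzyloxy)-3-methoxybenzyl alcohol, 5-bromo-2-hydroxy-3-methoxybenzaldehyde and 4-(benzyloxy)-3-methoxybenzaldehyde are taken to be purchasable. Lactone atoms are numbered C1 (C=O), C2, C3, C4 (OCH2). Ring A sits on the C2 methylene, ring B on the C3 methylene, and ring C is the aryl ketone ring.

**Step 1**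
Reactants: 1 2,2-dimethyl-1,3-dioxan-5-one; 2 benzyl 2-(diethoxyphosphoryl)acetate
Product: 3 benzyl 2-(2,2-dimethyl-1,3-dioxan-5-ylidene)acetate
Conditions: NaH, THF, 0 °C to rt
Reagents that add atoms: none
Why: Horner–Wadsworth–Emmons olefination of an unhindered symmetric ketone, so no alkene isomer or stereocentre is at stake.

**Step 2**
Reactants: 3 benzyl 2-(2,2-dimethyl-1,3-dioxan-5-ylidene)acetate
Product: 4 2-(2,2-dimethyl-1,3-dioxan-5-yl)acetic acid
Conditions: H2 (1 atm), 10% Pd/C, EtOAc, rt; acid kept cold and used at once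
Reagents that add atoms: none
Why: Catalytic hydrogenation saturates the trisubstituted alkene and hydrogenolyses the benzyl ester in one operation, and prompt use keeps the free acid from cleaving its own acetonide.

**Step 3**
Reactants: 4 2-(2,2-dimethyl-1,3-dioxan-5-yl)acetic acid; 5 (R)-4-benzyloxazolidin-2-one
Product: 7 (R)-4-benzyl-3-[2-(2,2-dimethyl-1,3-dioxan-5-yl)acetyl]oxazolidin-2-one, via mixed pivalic anhydride 6 (not isolated)
Conditions: t-BuCOCl, Et3N, THF, −20 °C; then LiCl, 5, rt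
Reagents that add atoms: none
Why: Mixed-anhydride N-acylation of the oxazolidinone, which attacks the less hindered acyl carbon under basic conditions that leave the acetonide intact.

**Step 4**
Reactants: 8 [4-(benzyloxy)-3-methoxyphenyl]methanol
Product: 9 1-(benzyloxy)-4-(bromomethyl)-2-methoxybenzene
Conditions: PBr3, Et2O, 0 °C; used freshly
Reagents that add atoms: phosphorus tribromide, BrP(Br)Br
Why: Bromide displaces the phosphite ester of the electron-rich benzylic alcohol (SN2), a standard alcohol-to-bromide conversion.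

**Step 5**
Reactants: 7 (R)-4-benzyl-3-[2-(2,2-dimethyl-1,3-dioxan-5-yl)acetyl]oxazolidin-2-one; 9 1-(benzyloxy)-4-(bromomethyl)-2-methoxybenzene
Product: 11 (R)-4-benzyl-3-[(2R)-3-[4-(benzyloxy)-3-methoxyphenyl]-2-(2,2-dimethyl-1,3-dioxan-5-yl)propanoyl]oxazolidin-2-one, via sodium Z-enolate 10 (not isolated)
Conditions: NaN(SiMe3)2, THF, −78 °C; then 9, −78 to −30 °C
Reagents that add atoms: none
Why: Evans asymmetric alkylation, in which the chelated sodium Z-enolate is benzylated on the face opposite the C4 benzyl group of the (R)-auxiliary and so sets the later lactone C2 as R.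

**Step 6**
Reactants: 11 (R)-4-benzyl-3-[(2R)-3-[4-(benzyloxy)-3-methoxyphenyl]-2-(2,2-dimethyl-1,3-dioxan-5-yl)propanoyl]oxazolidin-2-one
Product: 13 (2R)-3-[4-(benzyloxy)-3-methoxyphenyl]-2-(2,2-dimethyl-1,3-dioxan-5-yl)propanoic acid, via lithium percarboxylate 12 (not isolated)
Conditions: LiOH, H2O2, THF/H2O, 0 °C; then Na2SO3; then HCl to pH 4, 0 °C
Reagents that add atoms: hydrogen peroxide, OO
Why: Hydroperoxide cleaves the exocyclic imide carbonyl selectively without epimerising C2, sulfite reduces the peracid, and acidification only to pH 4 in the cold keeps the acetonide.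

**Step 7**
Reactants: 13 (2R)-3-[4-(benzyloxy)-3-methoxyphenyl]-2-(2,2-dimethyl-1,3-dioxan-5-yl)propanoic acid
Product: 15 (3R,4S)-3-[4-(benzyloxy)-3-methoxybenzyl]-4-(hydroxymethyl)dihydrofuran-2(3H)-one, via dihydroxy acid 14 (not isolated)
Conditions: TsOH·H2O (0.1 equiv), wet THF, 50 °C, held until the cis/trans composition is constant
Reagents that add atoms: none
Why: Acid hydrolyses the acetonide to dihydroxy acid 14, and either of its two diastereotopic CH2OH groups then adds to the protonated carboxyl and expels water; the closest known reaction type is the acid-catalysed lactonisation of a γ-hydroxy acid (intramolecular Fischer esterification). The single ring closes in the 5-exo-trig mode at the carboxyl carbon and forms the C4–O bond. The new stereocentre C3 is fixed by which CH2OH closes, and this is ruled by the C2 stereocentre of step 5, because in the trans-lactone the C2 arylmethyl and C3 hydroxymethyl groups avoid the eclipsing strain of the cis isomer. The free CH2OH of either lactone can add to the lactone carbonyl to give a bicyclic hemiorthoester that collapses to the other lactone, so cis and trans interconvert by acyl transfer (and by reversible hydrolysis) while the C2–H is never removed. The step needs group selectivity between the two CH2OH groups, which the C2 substituent secures thermodynamically under non-enolising acid; the benzyl ether and arene are inert to catalytic TsOH, and residual cis isomer is removed by chromatography and can be re-equilibrated.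

**Step 8**
Reactants: 15 (3R,4S)-3-[4-(benzyloxy)-3-methoxybenzyl]-4-(hydroxymethyl)dihydrofuran-2(3H)-one
Product: 16 (3R,4R)-3-[4-(benzyloxy)-3-methoxybenzyl]-4-(iodomethyl)dihydrofuran-2(3H)-one
Conditions: I2, PPh3, imidazole, CH2Cl2, 0 °C to rt
Reagents that add atoms: iodine, II
Why: Appel-type iodination in which iodide displaces the alkoxyphosphonium group at the primary carbon (SN2), leaving both stereocentres untouched.

**Step 9**
Reactants: 17 5-bromo-2-hydroxy-3-methoxybenzaldehyde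
Product: 18 2-(benzyloxy)-5-bromo-3-methoxybenzaldehyde
Conditions: BnBr, K2CO3, DMF, 50 °C
Reagents that add atoms: benzyl bromide, BrCc1ccccc1
Why: Williamson etherification of the phenoxide, which forms easily because of the ortho-formyl group.

**Step 10**
Reactants: 18 2-(benzyloxy)-5-bromo-3-methoxybenzaldehyde
Product: 20 2-[2-(benzyloxy)-5-bromo-3-methoxyphenyl]acetonitrile, via N-(1-tosylvinyl)formamide 19 (not isolated)
Conditions: TosMIC, KOt-Bu, DME, −50 to −30 °C; then MeOH, reflux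
Reagents that add atoms: p-toluenesulfonylmethyl isocyanide (TosMIC), [C-]#[N+]CS(=O)(=O)c1ccc(C)cc1
Why: Van Leusen reductive cyanation, in which the TosMIC anion adds to the aldehyde, the oxazoline opens to the vinylformamide, and methoxide then removes the formyl group with loss of sulfinate to give the one-carbon-homologated nitrile.

**Step 11**
Reactants: 20 2-[2-(benzyloxy)-5-bromo-3-methoxyphenyl]acetonitrile
Product: 21 2-[2-(benzyloxy)-5-bromo-3-methoxyphenyl]acetic acid
Conditions: KOH, EtOH/H2O, reflux; then HCl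
Reagents that add atoms: potassium hydroxide, [K+].[OH-]; water, O
Why: Alkaline nitrile hydrolysis via the amide, to which the aryl bromide and the benzyl ether are stable.

**Step 12**
Reactants: 21 2-[2-(benzyloxy)-5-bromo-3-methoxyphenyl]acetic acid; 5 (R)-4-benzyloxazolidin-2-one
Product: 23 (R)-4-benzyl-3-{2-[2-(benzyloxy)-5-bromo-3-methoxyphenyl]acetyl}oxazolidin-2-one, via mixed pivalic anhydride 22 (not isolated)
Conditions: t-BuCOCl, Et3N, THF, −20 °C; then LiCl, 5, rt
Reagents that add atoms: none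
Why: Mixed-anhydride N-acylation as in step 3, with no stereocentre formed.

**Step 13**
Reactants: 23 (R)-4-benzyl-3-{2-[2-(benzyloxy)-5-bromo-3-methoxyphenyl]acetyl}oxazolidin-2-one; 24 4-(benzyloxy)-3-methoxybenzaldehyde
Product: 27 (R)-4-benzyl-3-[(2R,3R)-2-[2-(benzyloxy)-5-bromo-3-methoxyphenyl]-3-[4-(benzyloxy)-3-methoxyphenyl]-3-hydroxypropanoyl]oxazolidin-2-one, via dibutylboron Z-enolate 25 (not isolated), via boron aldolate 26 (not isolated)
Conditions: n-Bu2BOTf, i-Pr2NEt, CH2Cl2, −78 to 0 °C; then 24, −78 to 0 °C; then H2O2, MeOH, pH 7 buffer, 0 °C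
Reagents that add atoms: none
Why: Evans syn aldol, in which the Z-boron enolate reacts through a Zimmerman–Traxler chair on the face opposite the C4 benzyl group of the (R)-auxiliary to give the (2R,3R) adduct, whose C2 becomes the side-chain (S) centre of the target.

**Step 14**
Reactants: 27 (R)-4-benzyl-3-[(2R,3R)-2-[2-(benzyloxy)-5-bromo-3-methoxyphenyl]-3-[4-(benzyloxy)-3-methoxyphenyl]-3-hydroxypropanoyl]oxazolidin-2-one
Product: 28 (1R,2S)-2-[2-(benzyloxy)-5-bromo-3-methoxyphenyl]-1-[4-(benzyloxy)-3-methoxyphenyl]propane-1,3-diol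
Conditions: LiBH4, H2O (1 equiv), THF, 0 °C
Reagents that add atoms: none
Why: Borohydride reduction of the imide carbonyl to the primary alcohol releases the auxiliary and at 0 °C outruns retro-aldol, so both centres are kept (the descriptor of C2 changes by priority only).

**Step 15**
Reactants: 28 (1R,2S)-2-[2-(benzyloxy)-5-bromo-3-methoxyphenyl]-1-[4-(benzyloxy)-3-methoxyphenyl]propane-1,3-diol
Product: 29 (1R,2S)-2-[2-(benzyloxy)-5-bromo-3-methoxyphenyl]-1-[4-(benzyloxy)-3-methoxyphenyl]-1,3-bis(tert-butyldimethylsilyloxy)propane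
Conditions: TBSOTf, 2,6-lutidine, CH2Cl2, 0 °C
Reagents that add atoms: tert-butyldimethylsilyl triflate, CC(C)(C)[Si](C)(C)OS(=O)(=O)C(F)(F)F
Why: The silyl triflate with a hindered base silylates both the primary and the crowded benzylic hydroxyl, masking the diol for the organozinc coupling.

**Step 16**
Reactants: 16 (3R,4R)-3-[4-(benzyloxy)-3-methoxybenzyl]-4-(iodomethyl)dihydrofuran-2(3H)-one; 29 (1R,2S)-2-[2-(benzyloxy)-5-bromo-3-methoxyphenyl]-1-[4-(benzyloxy)-3-methoxyphenyl]-1,3-bis(tert-butyldimethylsilyloxy)propane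
Product: 31 (3R,4R)-3-[4-(benzyloxy)-3-methoxybenzyl]-4-{4-(benzyloxy)-3-[(1R,2S)-1-[4-(benzyloxy)-3-methoxyphenyl]-1,3-bis(tert-butyldimethylsilyloxy)propan-2-yl]-5-methoxybenzyl}dihydrofuran-2(3H)-one, via alkylzinc iodide 30 (not isolated)
Conditions: Zn dust (activated with BrCH2CH2Br and Me3SiCl), LiCl, THF, 40 °C; then 29, Pd(OAc)2 (3 mol %), SPhos (6 mol %), THF, 50 °C
Reagents that add atoms: none
Why: LiCl-assisted zinc insertion into the primary C–I bond gives an alkylzinc iodide that tolerates the lactone, and Negishi coupling follows by oxidative addition of the unhindered aryl bromide to zerovalent palladium, transmetalation and reductive elimination, which SPhos speeds past β-hydride elimination without touching a stereocentre.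

**Step 17**
Reactants: 31 (3R,4R)-3-[4-(benzyloxy)-3-methoxybenzyl]-4-{4-(benzyloxy)-3-[(1R,2S)-1-[4-(benzyloxy)-3-methoxyphenyl]-1,3-bis(tert-butyldimethylsilyloxy)propan-2-yl]-5-methoxybenzyl}dihydrofuran-2(3H)-one
Product: 32 (3R,4R)-3-[4-(benzyloxy)-3-methoxybenzyl]-4-{4-(benzyloxy)-3-[(1R,2S)-1-[4-(benzyloxy)-3-methoxyphenyl]-1,3-dihydroxypropan-2-yl]-5-methoxybenzyl}dihydrofuran-2(3H)-one
Conditions: Bu4NF, AcOH (1:1), THF, rt to 40 °C
Reagents that add atoms: none
Why: Fluoride cleaves both silyl ethers, and the acetic acid buffer keeps the medium from opening or epimerising the lactone.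

**Step 18**
Reactants: 32 (3R,4R)-3-[4-(benzyloxy)-3-methoxybenzyl]-4-{4-(benzyloxy)-3-[(1R,2S)-1-[4-(benzyloxy)-3-methoxyphenyl]-1,3-dihydroxypropan-2-yl]-5-methoxybenzyl}dihydrofuran-2(3H)-one
Product: 33 (3R,4R)-3-[4-(benzyloxy)-3-methoxybenzyl]-4-{4-(benzyloxy)-3-[(2S)-1-[4-(benzyloxy)-3-methoxyphenyl]-3-hydroxy-1-oxopropan-2-yl]-5-methoxybenzyl}dihydrofuran-2(3H)-one
Conditions: activated MnO2 (excess), CH2Cl2, rt, short contact
Reagents that add atoms: none
Why: Chemoselective MnO2 oxidation of the benzylic carbinol leaves the primary aliphatic alcohol, and the neutral heterogeneous conditions are chosen to keep the now enolisable benzylic (S) centre and to avoid retro-aldol loss of formaldehyde.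

**Step 19**
Reactants: 33 (3R,4R)-3-[4-(benzyloxy)-3-methoxybenzyl]-4-{4-(benzyloxy)-3-[(2S)-1-[4-(benzyloxy)-3-methoxyphenyl]-3-hydroxy-1-oxopropan-2-yl]-5-methoxybenzyl}dihydrofuran-2(3H)-one
Product: 34 (3R,4R)-3-(4-hydroxy-3-methoxybenzyl)-4-{4-hydroxy-3-[(2S)-3-hydroxy-1-(4-hydroxy-3-methoxyphenyl)-1-oxopropan-2-yl]-5-methoxybenzyl}dihydrofuran-2(3H)-one
Conditions: H2 (1 atm), 10% Pd/C, EtOAc, rt; stopped after three equivalents of H2
Reagents that add atoms: none
Why: Hydrogenolysis of the three aryl benzyl ethers is faster than reduction of the electron-rich aryl ketone, and without acid or base neither the side-chain centre epimerises nor the ring B phenol cyclises onto the ketone.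

**Compound list**
1 | 2,2-dimethyl-1,3-dioxan-5-one | CC1(C)OCC(=O)CO1 | starting material
2 | benzyl 2-(diethoxyphosphoryl)acetate | CCOP(=O)(CC(=O)OCc1ccccc1)OCC | starting material
3 | benzyl 2-(2,2-dimethyl-1,3-dioxan-5-ylidene)acetate | CC1(C)OCC(=CC(=O)OCc2ccccc2)CO1 | intermediate
4 | 2-(2,2-dimethyl-1,3-dioxan-5-yl)acetic acid | CC1(C)OCC(CC(=O)O)CO1 | intermediate
5 | (R)-4-benzyloxazolidin-2-one | O=C1N[C@H](Cc2ccccc2)CO1 | starting material
6 | 2-(2,2-dimethyl-1,3-dioxan-5-yl)acetic pivalic anhydride | CC(C)(C)C(=O)OC(=O)CC1COC(C)(C)OC1 | intermediate (not isolated)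
7 | (R)-4-benzyl-3-[2-(2,2-dimethyl-1,3-dioxan-5-yl)acetyl]oxazolidin-2-one | O=C1OC[C@@H](Cc2ccccc2)N1C(=O)CC1COC(C)(C)OC1 | intermediate
8 | [4-(benzyloxy)-3-methoxyphenyl]methanol | COc1cc(CO)ccc1OCc1ccccc1 | starting material
9 | 1-(benzyloxy)-4-(bromomethyl)-2-methoxybenzene | COc1cc(CBr)ccc1OCc1ccccc1 | intermediate
10 | sodium Z-enolate of 7 | [Na+].[O-]/C(=C\C1COC(C)(C)OC1)N1C(=O)OC[C@H]1Cc1ccccc1 | intermediate (not isolated)
11 | (R)-4-benzyl-3-[(2R)-3-[4-(benzyloxy)-3-methoxyphenyl]-2-(2,2-dimethyl-1,3-dioxan-5-yl)propanoyl]oxazolidin-2-one | COc1cc(C[C@@H](C(=O)N2[C@H](Cc3ccccc3)COC2=O)C2COC(C)(C)OC2)ccc1OCc1ccccc1 | intermediate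
12 | lithium (2R)-3-[4-(benzyloxy)-3-methoxyphenyl]-2-(2,2-dimethyl-1,3-dioxan-5-yl)propaneperoxoate | COc1cc(C[C@@H](C(=O)O[O-])C2COC(C)(C)OC2)ccc1OCc1ccccc1.[Li+] | intermediate (not isolated)
13 | (2R)-3-[4-(benzyloxy)-3-methoxyphenyl]-2-(2,2-dimethyl-1,3-dioxan-5-yl)propanoic acid | COc1cc(C[C@@H](C(=O)O)C2COC(C)(C)OC2)ccc1OCc1ccccc1 | intermediate
14 | (2R)-2-[4-(benzyloxy)-3-methoxybenzyl]-4-hydroxy-3-(hydroxymethyl)butanoic acid | COc1cc(C[C@@H](C(=O)O)C(CO)CO)ccc1OCc1ccccc1 | intermediate (not isolated)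
15 | (3R,4S)-3-[4-(benzyloxy)-3-methoxybenzyl]-4-(hydroxymethyl)dihydrofuran-2(3H)-one (trans) | COc1cc(C[C@H]2C(=O)OC[C@@H]2CO)ccc1OCc1ccccc1 | intermediate
16 | (3R,4R)-3-[4-(benzyloxy)-3-methoxybenzyl]-4-(iodomethyl)dihydrofuran-2(3H)-one | COc1cc(C[C@H]2C(=O)OC[C@@H]2CI)ccc1OCc1ccccc1 | intermediate
17 | 5-bromo-2-hydroxy-3-methoxybenzaldehyde | COc1cc(Br)cc(C=O)c1O | starting material
18 | 2-(benzyloxy)-5-bromo-3-methoxybenzaldehyde | COc1cc(Br)cc(C=O)c1OCc1ccccc1 | intermediate
19 | N-{2-[2-(benzyloxy)-5-bromo-3-methoxyphenyl]-1-tosylvinyl}formamide (alkene geometry not defined; potassium salt in the flask) | COc1cc(Br)cc(C=C(NC=O)S(=O)(=O)c2ccc(C)cc2)c1OCc1ccccc1 | intermediate (not isolated)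
20 | 2-[2-(benzyloxy)-5-bromo-3-methoxyphenyl]acetonitrile | COc1cc(Br)cc(CC#N)c1OCc1ccccc1 | intermediate
21 | 2-[2-(benzyloxy)-5-bromo-3-methoxyphenyl]acetic acid | COc1cc(Br)cc(CC(=O)O)c1OCc1ccccc1 | intermediate
22 | 2-[2-(benzyloxy)-5-bromo-3-methoxyphenyl]acetic pivalic anhydride | COc1cc(Br)cc(CC(=O)OC(=O)C(C)(C)C)c1OCc1ccccc1 | intermediate (not isolated)
23 | (R)-4-benzyl-3-{2-[2-(benzyloxy)-5-bromo-3-methoxyphenyl]acetyl}oxazolidin-2-one | COc1cc(Br)cc(CC(=O)N2C(=O)OC[C@H]2Cc2ccccc2)c1OCc1ccccc1 | intermediate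
24 | 4-(benzyloxy)-3-methoxybenzaldehyde | COc1cc(C=O)ccc1OCc1ccccc1 | starting material
25 | dibutylboron Z-enolate of 23 | CCCCB(CCCC)O/C(=C\c1cc(Br)cc(OC)c1OCc1ccccc1)N1C(=O)OC[C@H]1Cc1ccccc1 | intermediate (not isolated)
26 | O-dibutylboryl aldolate of 27 | O=C1OC[C@@H](Cc2ccccc2)N1C(=O)[C@H](c1cc(Br)cc(OC)c1OCc1ccccc1)[C@@H](OB(CCCC)CCCC)c1ccc(OCc2ccccc2)c(OC)c1 | intermediate (not isolated)
27 | (R)-4-benzyl-3-[(2R,3R)-2-[2-(benzyloxy)-5-bromo-3-methoxyphenyl]-3-[4-(benzyloxy)-3-methoxyphenyl]-3-hydroxypropanoyl]oxazolidin-2-one | O=C1OC[C@@H](Cc2ccccc2)N1C(=O)[C@H](c1cc(Br)cc(OC)c1OCc1ccccc1)[C@@H](O)c1ccc(OCc2ccccc2)c(OC)c1 | intermediate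
28 | (1R,2S)-2-[2-(benzyloxy)-5-bromo-3-methoxyphenyl]-1-[4-(benzyloxy)-3-methoxyphenyl]propane-1,3-diol | OC[C@H](c1cc(Br)cc(OC)c1OCc1ccccc1)[C@@H](O)c1ccc(OCc2ccccc2)c(OC)c1 | intermediate
29 | (1R,2S)-2-[2-(benzyloxy)-5-bromo-3-methoxyphenyl]-1-[4-(benzyloxy)-3-methoxyphenyl]-1,3-bis(tert-butyldimethylsilyloxy)propane | CC(C)(C)[Si](C)(C)OC[C@H](c1cc(Br)cc(OC)c1OCc1ccccc1)[C@@H](O[Si](C)(C)C(C)(C)C)c1ccc(OCc2ccccc2)c(OC)c1 | intermediate
30 | {[(3R,4R)-4-[4-(benzyloxy)-3-methoxybenzyl]-5-oxotetrahydrofuran-3-yl]methyl}zinc iodide | COc1cc(C[C@H]2C(=O)OC[C@@H]2C[Zn]I)ccc1OCc1ccccc1 | intermediate (not isolated)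
31 | (3R,4R)-3-[4-(benzyloxy)-3-methoxybenzyl]-4-{4-(benzyloxy)-3-[(1R,2S)-1-[4-(benzyloxy)-3-methoxyphenyl]-1,3-bis(tert-butyldimethylsilyloxy)propan-2-yl]-5-methoxybenzyl}dihydrofuran-2(3H)-one | COc1cc(C[C@H]2C(=O)OC[C@@H]2Cc2cc(OC)c(OCc3ccccc3)c([C@@H](CO[Si](C)(C)C(C)(C)C)[C@@H](O[Si](C)(C)C(C)(C)C)c3ccc(OCc4ccccc4)c(OC)c3)c2)ccc1OCc1ccccc1 | intermediate
32 | (3R,4R)-3-[4-(benzyloxy)-3-methoxybenzyl]-4-{4-(benzyloxy)-3-[(1R,2S)-1-[4-(benzyloxy)-3-methoxyphenyl]-1,3-dihydroxypropan-2-yl]-5-methoxybenzyl}dihydrofuran-2(3H)-one | COc1cc(C[C@H]2C(=O)OC[C@@H]2Cc2cc(OC)c(OCc3ccccc3)c([C@@H](CO)[C@@H](O)c3ccc(OCc4ccccc4)c(OC)c3)c2)ccc1OCc1ccccc1 | intermediate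
33 | (3R,4R)-3-[4-(benzyloxy)-3-methoxybenzyl]-4-{4-(benzyloxy)-3-[(2S)-1-[4-(benzyloxy)-3-methoxyphenyl]-3-hydroxy-1-oxopropan-2-yl]-5-methoxybenzyl}dihydrofuran-2(3H)-one | COc1cc(C[C@H]2C(=O)OC[C@@H]2Cc2cc(OC)c(OCc3ccccc3)c([C@@H](CO)C(=O)c3ccc(OCc4ccccc4)c(OC)c3)c2)ccc1OCc1ccccc1 | intermediate
34 | (3R,4R)-3-(4-hydroxy-3-methoxybenzyl)-4-{4-hydroxy-3-[(2S)-3-hydroxy-1-(4-hydroxy-3-methoxyphenyl)-1-oxopropan-2-yl]-5-methoxybenzyl}dihydrofuran-2(3H)-one (CNP0191394.1) | COc1cc(C[C@H]2C(=O)OC[C@@H]2Cc2cc(OC)c(O)c([C@@H](CO)C(=O)c3ccc(O)c(OC)c3)c2)ccc1O | target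

**Step count**
Total step count: 19.
Longest linear sequence: 11 steps (steps 1–3, 5–8 and 16–19; the ring B branch, steps 9–15 and 16–19, is equally long).

**Steps most likely to fail**

Step 16. The electron-rich aryl bromide may add to palladium slowly, so that the alkylzinc is lost by protonation or β-hydride elimination before it transmetalates. In that case the preformed organometallic is given up. Iodide 16 and bromide 29 are joined directly by nickel-catalysed reductive cross-electrophile coupling (NiI2, 4,4'-di-tert-butyl-2,2'-bipyridine, Zn powder, NaI, DMA, 60 °C). The arylnickel species captures the primary alkyl radical formed from 16; the radical sits on the exocyclic CH2, so C3 is not touched. The fallback sets out from 16 and 29 and comes back at 31; it makes no compound beyond the list (none F0).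

Step 18. On the oxide surface the product may lose formaldehyde by retro-aldol, dehydrate to the enone or epimerise at the newly acidic benzylic CH, or the hindered carbinol may convert incompletely. Chemoselectivity is then taken from a protecting group instead of from the oxidant. Diol 32 is silylated at the primary hydroxyl only (TBSCl, imidazole, CH2Cl2, 0 °C) to the mono-silyl ether F1. Its remaining benzylic alcohol is oxidised under buffered, non-basic conditions (Dess–Martin periodinane, NaHCO3, CH2Cl2, 0 °C) to the β-silyloxy ketone F2, which cannot undergo retro-aldol. Mild acidic desilylation (HF·pyridine, pyridine, THF, 0 °C) then returns to 33. The fallback sets out from 32 and comes back at 33.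

Step 7. The thermodynamic preference between the two hydroxymethyl groups may be too small, so that a large share of cis-lactone remains at equilibrium. The cis isomer is then converted by exchanging the roles of its two CH2 groups, not by further equilibration. The same acid treatment of 13 is run, and the cis-(hydroxymethyl) lactone F3 is separated from 15. It is iodinated (I2, PPh3, imidazole, CH2Cl2) to the cis-(iodomethyl) lactone F4. The lactone of F4 is opened with exactly one equivalent of LiOH (THF/H2O, 0 °C) to the lithium hydroxy iodo carboxylate F5. On warming to 40 °C the carboxylate displaces iodide (5-exo-tet SN2), so the former CH2I enters the ring and the former ring CH2O becomes the free CH2OH; this is trans-lactone 15, with C2 never enolised. The fallback sets out from 13 and comes back at 15.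

**Further compounds**
F0 | step 16 | none | none
F1 | step 18 | (3R,4R)-3-[4-(benzyloxy)-3-methoxybenzyl]-4-{4-(benzyloxy)-3-[(1R,2S)-1-[4-(benzyloxy)-3-methoxyphenyl]-3-(tert-butyldimethylsilyloxy)-1-hydroxypropan-2-yl]-5-methoxybenzyl}dihydrofuran-2(3H)-one | COc1cc(C[C@H]2C(=O)OC[C@@H]2Cc2cc(OC)c(OCc3ccccc3)c([C@@H](CO[Si](C)(C)C(C)(C)C)[C@@H](O)c3ccc(OCc4ccccc4)c(OC)c3)c2)ccc1OCc1ccccc1
F2 | step 18 | (3R,4R)-3-[4-(benzyloxy)-3-methoxybenzyl]-4-{4-(benzyloxy)-3-[(2S)-1-[4-(benzyloxy)-3-methoxyphenyl]-3-(tert-butyldimethylsilyloxy)-1-oxopropan-2-yl]-5-methoxybenzyl}dihydrofuran-2(3H)-one | COc1cc(C[C@H]2C(=O)OC[C@@H]2Cc2cc(OC)c(OCc3ccccc3)c([C@@H](CO[Si](C)(C)C(C)(C)C)C(=O)c3ccc(OCc4ccccc4)c(OC)c3)c2)ccc1OCc1ccccc1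
F3 | step 7 | (3R,4R)-3-[4-(benzyloxy)-3-methoxybenzyl]-4-(hydroxymethyl)dihydrofuran-2(3H)-one (cis) | COc1cc(C[C@H]2C(=O)OC[C@H]2CO)ccc1OCc1ccccc1
F4 | step 7 | (3R,4S)-3-[4-(benzyloxy)-3-methoxybenzyl]-4-(iodomethyl)dihydrofuran-2(3H)-one (cis) | COc1cc(C[C@H]2C(=O)OC[C@H]2CI)ccc1OCc1ccccc1
F5 | step 7 | lithium (2R,3S)-2-[4-(benzyloxy)-3-methoxybenzyl]-3-(hydroxymethyl)-4-iodobutanoate | COc1cc(C[C@@H](C(=O)[O-])[C@@H](CO)CI)ccc1OCc1ccccc1.[Li+]
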